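Ring A is cut across C1–C6 and C2–C3. Its substitution alternates: oxygen on C2, C4 and C6, the butyryl group on C1, and the methylene bridges to the acetyl and propionyl rings on C3 and C5. That pattern is the sum of a 1-methoxy-1,3-bis(silyloxy)diene and a β-alkoxy ynone, so one [4+2] addition with aromatisation builds the hexasubstituted ring with both bridges and the acyl group already in place. The diene is methyl acetoacetate alkylated at C4 and then at C2 by the bromomethyl forms of the two outer rings, whose acyl-dione units are masked as isoxazoles and carry no acidic C–H.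

Key step: step 14

Remarks on the chemistry (assumptions)
- Ring A numbering: C1 butyryl, C2 O, C3 bridge to the acetyl ring, C4 O, C5 bridge to the propionyl ring, C6 O. "Arm M" is the (6-methoxy-3,7,7-trimethyl-4-oxo-4,7-dihydro-1,2-benzoxazol-5-yl)methyl group; "arm E" is its 3-ethyl analogue.
- A ring carbon that holds both OMe and OSiMe3 is assumed to lose methanol, not silanol, once a proton or silyl cation is present. The cycloaddition product is therefore written with a free C6–OH; a C6 methyl ether formed by purely thermal silanol loss would be cleaved in step 15 to the same compound 25.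
- 1-Ethoxyalkynes expel ethene near 100 °C, so the cycloaddition is held at or below 60 °C.
- BBr3 is used in step 15 because the boron chelate between C6–OH and the ketone would leave the C2 ethyl ether unassisted toward BCl3.
- Any isoxazole or enol-ether regioisomer of a masked outer ring would unmask to the same acylfilicinic ring, so a minor isomer in steps 2, 3, 6 or 7 costs material, not the route.
- Compounds 1 and 6 are taken to be commercial.

Step 1
Reactants: 1 1-(2,4,6-trihydroxyphenyl)ethan-1-one
Product: 2 2-acetyl-3,5-dihydroxy-4,6,6-trimethylcyclohexa-2,4-dien-1-one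
Conditions: MeI (3.1 equiv), NaOMe, MeOH, 0 → 65 °C; then 1 M HCl
Reagents that add atoms: iodomethane, CI
Why: Base-mediated C-methylation of the phloroglucinol anion with dearomatisation at the geminal carbon is long-known for acylphloroglucinols; three equivalents should stop mainly at the tri-C-methyl stage, which has only one possible constitution, and the lower and higher homologues are removed by chromatography.

Step 2
Reactants: 2 2-acetyl-3,5-dihydroxy-4,6,6-trimethylcyclohexa-2,4-dien-1-one
Product: 3 2-acetyl-3-hydroxy-5-methoxy-4,6,6-trimethylcyclohexa-2,4-dien-1-one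
Conditions: Me3SiCHN2 (1.05 equiv), MeOH/toluene, 0 °C
Reagents that add atoms: (trimethylsilyl)diazomethane, C[Si](C)(C)C=[N+]=[N-]
Why: O-Methylation of an acidic enol by a diazoalkane; the C5 hydroxyl is the only enol OH outside the hydrogen-bonded 2-acyl-1,3-dione chelate and should be methylated first, which leaves C1 as a free ketone for step 3.

Step 3
Reactants: 3 2-acetyl-3-hydroxy-5-methoxy-4,6,6-trimethylcyclohexa-2,4-dien-1-one
Product: 4 6-methoxy-3,5,7,7-tetramethyl-1,2-benzoxazol-4(7H)-one
Conditions: NH2OH·HCl, NaOAc, MeOH, 60 °C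
Reagents that add atoms: hydroxylamine hydrochloride, NO.Cl
Why: Isoxazole synthesis from a 2-acyl-1,3-dione and hydroxylamine (oxime formation at the side-chain carbonyl, then cyclodehydration); closure should go to C1, the one ring carbonyl that is a plain ketone, because C3 is the deactivated carbonyl carbon of the vinylogous ester.

Step 4
Reactants: 4 6-methoxy-3,5,7,7-tetramethyl-1,2-benzoxazol-4(7H)-one
Product: 5 5-(bromomethyl)-6-methoxy-3,7,7-trimethyl-1,2-benzoxazol-4(7H)-one
Conditions: NBS (1.05 equiv), AIBN (cat.), PhCF3, 80 °C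
Reagents that add atoms: N-bromosuccinimide, O=C1CCC(=O)N1Br
Why: Wohl–Ziegler allylic bromination; the C5 methyl group is the only allylic C–H site (C7 is quaternary) and sits on a β-alkoxy enone like the methyl group of a 3-methylchromone, a substrate type that is brominated at that methyl group under these conditions.

Step 5
Reactants: 6 1-(2,4,6-trihydroxyphenyl)propan-1-one
Product: 7 3,5-dihydroxy-4,6,6-trimethyl-2-propanoylcyclohexa-2,4-dien-1-one
Conditions: MeI (3.1 equiv), NaOMe, MeOH, 0 → 65 °C; then 1 M HCl
Reagents that add atoms: iodomethane, CI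
Why: The same threefold C-methylation with dearomatisation as in step 1, the side chain being a spectator.

Step 6
Reactants: 7 3,5-dihydroxy-4,6,6-trimethyl-2-propanoylcyclohexa-2,4-dien-1-one
Product: 8 3-hydroxy-5-methoxy-4,6,6-trimethyl-2-propanoylcyclohexa-2,4-dien-1-one
Conditions: Me3SiCHN2 (1.05 equiv), MeOH/toluene, 0 °C
Reagents that add atoms: (trimethylsilyl)diazomethane, C[Si](C)(C)C=[N+]=[N-]
Why: Diazoalkane O-methylation of the one non-chelated enol hydroxyl, as in step 2.

Step 7
Reactants: 8 3-hydroxy-5-methoxy-4,6,6-trimethyl-2-propanoylcyclohexa-2,4-dien-1-one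
Product: 9 3-ethyl-6-methoxy-5,7,7-trimethyl-1,2-benzoxazol-4(7H)-one
Conditions: NH2OH·HCl, NaOAc, MeOH, 60 °C
Reagents that add atoms: hydroxylamine hydrochloride, NO.Cl
Why: Oxime formation and cyclodehydration to the fused isoxazole as in step 3, with closure onto the plain ketone C1.

Step 8
Reactants: 9 3-ethyl-6-methoxy-5,7,7-trimethyl-1,2-benzoxazol-4(7H)-one
Product: 10 5-(bromomethyl)-3-ethyl-6-methoxy-7,7-dimethyl-1,2-benzoxazol-4(7H)-one
Conditions: NBS (1.0 equiv), AIBN (cat.), PhCF3, 80 °C
Reagents that add atoms: N-bromosuccinimide, O=C1CCC(=O)N1Br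
Why: Wohl–Ziegler bromination as in step 4; the CH2 of the ethyl group hangs on an electron-poor C=N carbon and should be attacked more slowly by the electrophilic bromine atom than the allylic methyl group, and conversion is held just short of completion to protect that margin.

Step 9
Reactants: 11 butanoyl chloride
Product: 12 N-methoxy-N-methylbutanamide
Conditions: MeNH(OMe)·HCl, K2CO3, EtOAc/H2O, 0 °C
Reagents that add atoms: N,O-dimethylhydroxylamine hydrochloride, CNOC.Cl
Why: Schotten–Baumann N-acylation of the amine by the acid chloride, with carbonate taking up the acid.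

Step 10
Reactants: 13 ethoxyacetylene; 12 N-methoxy-N-methylbutanamide
Product: 15 1-ethoxyhex-1-yn-3-one, via lithium ethoxyacetylide 14 (not isolated)
Conditions: n-BuLi, THF, −78 °C; then 12, −78 → −20 °C; aq. NH4Cl, 0 °C
Reagents that add atoms: none
Why: Weinreb ketone synthesis; the chelated tetrahedral adduct resists a second addition and releases the ynone only on quenching, and the product is kept cold and used at once because alkoxy ynones hydrate readily.

Step 11
Reactants: 16 methyl acetoacetate; 5 5-(bromomethyl)-6-methoxy-3,7,7-trimethyl-1,2-benzoxazol-4(7H)-one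
Product: 18 methyl 5-(6-methoxy-3,7,7-trimethyl-4-oxo-4,7-dihydro-1,2-benzoxazol-5-yl)-3-oxopentanoate, via acetoacetate dianion 17 (not isolated)
Conditions: NaH, THF, 0 °C; n-BuLi, 0 °C; then 5, −78 → 0 °C; 1 M HCl, 0 °C
Reagents that add atoms: none
Why: γ-Alkylation of the acetoacetate dianion; the more basic terminal carbanion should displace the primary allylic bromide by SN2, and the arm offers no acidic C–H to quench it.

Step 12
Reactants: 18 methyl 5-(6-methoxy-3,7,7-trimethyl-4-oxo-4,7-dihydro-1,2-benzoxazol-5-yl)-3-oxopentanoate; 10 5-(bromomethyl)-3-ethyl-6-methoxy-7,7-dimethyl-1,2-benzoxazol-4(7H)-one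
Product: 20 methyl 2-(arm E)-4-(arm M)-3-oxobutanoate (racemic), via sodium enolate 19 (not isolated)
Conditions: NaH (1.0 equiv), THF, 0 °C; then 10 (1.0 equiv), 0 → 20 °C
Reagents that add atoms: none
Why: C-Alkylation of a β-keto ester sodium enolate by an allylic bromide; the new stereocentre at C2 forms without control as the racemate and is erased in step 13.

Step 13
Reactants: 20 methyl 2-(arm E)-4-(arm M)-3-oxobutanoate
Product: 22 (3Z)-1-methoxy-2-(arm E)-4-(arm M)-1,3-bis(trimethylsilyloxy)buta-1,3-diene, via mono(silyl enol ether) 21 (not isolated)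
Conditions: Me3SiOTf (2.4 equiv), NEt3 (3 equiv), Et2O, 0 → 20 °C; pentane, filtration under argon; used crude
Reagents that add atoms: trimethylsilyl trifluoromethanesulfonate, C[Si](C)(C)OS(=O)(=O)C(F)(F)F
Why: Soft enolisation and O-silylation with a silyl triflate and an amine, first at the ketone and then by 1,4-silylation of the unsaturated ester to the ketene acetal; equilibrating conditions should place arm M cis to OSiMe3 at C3=C4 (Z), the geometry that can reach the s-cis diene, while the C1=C2 geometry is immaterial.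

Step 14
Reactants: 22 (3Z)-1-methoxy-2-(arm E)-4-(arm M)-1,3-bis(trimethylsilyloxy)buta-1,3-diene; 15 1-ethoxyhex-1-yn-3-one
Product: 24 1-[2-ethoxy-4,6-dihydroxy-3-(arm M)-5-(arm E)phenyl]butan-1-one, via silyl ketal cycloadduct 23 (not isolated)
Conditions: toluene, 20 → 60 °C; then 1 M HCl, THF, 0 °C
Reagents that add atoms: none
Why: Proposed new method: the electron-rich diene and the push-pull ynone should combine by an asynchronous [4+2] addition in which C4 of the diene, its most nucleophilic carbon, bonds to the ethoxy-bearing conjugate-acceptor carbon of the ynone and the ketene acetal carbon then bonds to the carbon next to the ketone; should the first bond form alone, the allenolate closes on the silylated ester carbon by a 6-exo-trig Claisen-type addition and reaches the same ring. The closest known reaction type is the cycloaddition–aromatisation of 1-alkoxy-1,3-bis(silyloxy)buta-1,3-dienes with acetylenic esters and ketones, which gives resorcinols; new here are the alkoxy group on the alkyne and the full substitution of the diene. Ring A is thus closed as a six-membered ring by [4+2] cycloaddition, and on protic work-up the silyl methyl ketal carbon C6 gives up methanol and both silyl groups are lost, which aromatises the ring. No stereocentre has to be controlled, because the two sp3 ring carbons of cycloadduct 23 both become aromatic. The selectivity needed is regiochemical and the polarisation of the ynone secures it, since only its alkoxy carbon accepts a nucleophile, so the butyryl carbon ends between two oxygenated carbons. The arms should not interfere, because their enone β-carbons are fully substituted and they hold no acidic C–H, and the temperature stays below that at which the ethoxyalkyne fragments.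

Step 15
Reactants: 24 1-[2-ethoxy-4,6-dihydroxy-3-(arm M)-5-(arm E)phenyl]butan-1-one
Product: 25 1-{3-[(6-hydroxy-3,7,7-trimethyl-4-oxo-4,7-dihydro-1,2-benzoxazol-5-yl)methyl]-5-[(3-ethyl-6-hydroxy-7,7-dimethyl-4-oxo-4,7-dihydro-1,2-benzoxazol-5-yl)methyl]-2,4,6-trihydroxyphenyl}butan-1-one
Conditions: BBr3 (8 equiv), CH2Cl2, −78 → 20 °C; then MeOH/H2O
Reagents that add atoms: none
Why: Lewis-acid ether cleavage by BBr3 (bromide attack on the O-alkyl carbon of the boron-complexed ether) should remove the aryl ethyl ether and both vinylogous methyl esters, while the isoxazoles, the aryl ketone and the methylene bridges offer no bond that the reagent attacks.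

Step 16
Reactants: 25 1-{3-[(6-hydroxy-3,7,7-trimethyl-4-oxo-4,7-dihydro-1,2-benzoxazol-5-yl)methyl]-5-[(3-ethyl-6-hydroxy-7,7-dimethyl-4-oxo-4,7-dihydro-1,2-benzoxazol-5-yl)methyl]-2,4,6-trihydroxyphenyl}butan-1-one
Product: 27 CNP0325527.0, via bis(enaminone) 26 (not isolated)
Conditions: Mo(CO)6, MeCN/H2O, 80 °C; filter; then 2 M HCl, THF, 60 °C
Reagents that add atoms: water, O
Why: Reductive N–O cleavage of both isoxazoles by zerovalent molybdenum in wet acetonitrile should give the vinylogous amides, and aqueous acid then hydrolyses these enaminones to the enolised acyl-diones with ammonia trapped as its salt; acid is chosen because base would let the methylene bridges migrate between rings.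

Compound list
1 | 1-(2,4,6-trihydroxyphenyl)ethan-1-one | CC(=O)c1c(O)cc(O)cc1O | starting material
2 | 2-acetyl-3,5-dihydroxy-4,6,6-trimethylcyclohexa-2,4-dien-1-one | CC(=O)C1=C(O)C(C)=C(O)C(C)(C)C1=O | intermediate
3 | 2-acetyl-3-hydroxy-5-methoxy-4,6,6-trimethylcyclohexa-2,4-dien-1-one | CC(=O)C1=C(O)C(C)=C(OC)C(C)(C)C1=O | intermediate
4 | 6-methoxy-3,5,7,7-tetramethyl-1,2-benzoxazol-4(7H)-one | CC1=C(OC)C(C)(C)c2onc(C)c2C1=O | intermediate
5 | 5-(bromomethyl)-6-methoxy-3,7,7-trimethyl-1,2-benzoxazol-4(7H)-one | BrCC1=C(OC)C(C)(C)c2onc(C)c2C1=O | intermediate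
6 | 1-(2,4,6-trihydroxyphenyl)propan-1-one | CCC(=O)c1c(O)cc(O)cc1O | starting material
7 | 3,5-dihydroxy-4,6,6-trimethyl-2-propanoylcyclohexa-2,4-dien-1-one | CCC(=O)C1=C(O)C(C)=C(O)C(C)(C)C1=O | intermediate
8 | 3-hydroxy-5-methoxy-4,6,6-trimethyl-2-propanoylcyclohexa-2,4-dien-1-one | CCC(=O)C1=C(O)C(C)=C(OC)C(C)(C)C1=O | intermediate
9 | 3-ethyl-6-methoxy-5,7,7-trimethyl-1,2-benzoxazol-4(7H)-one | CC1=C(OC)C(C)(C)c2onc(CC)c2C1=O | intermediate
10 | 5-(bromomethyl)-3-ethyl-6-methoxy-7,7-dimethyl-1,2-benzoxazol-4(7H)-one | BrCC1=C(OC)C(C)(C)c2onc(CC)c2C1=O | intermediate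
11 | butanoyl chloride | CCCC(Cl)=O | starting material
12 | N-methoxy-N-methylbutanamide | CCCC(=O)N(C)OC | intermediate
13 | ethoxyacetylene | CCOC#C | starting material
14 | lithium ethoxyacetylide (not isolated) | CCOC#C[Li] | intermediate
15 | 1-ethoxyhex-1-yn-3-one | CCCC(=O)C#COCC | intermediate
16 | methyl acetoacetate | COC(=O)CC(C)=O | starting material
17 | methyl acetoacetate 2,4-dianion, sodium lithium salt (not isolated) | COC(=O)[CH-]C(=O)[CH2-].[Na+].[Li+] | intermediate
18 | methyl 5-(6-methoxy-3,7,7-trimethyl-4-oxo-4,7-dihydro-1,2-benzoxazol-5-yl)-3-oxopentanoate | COC(=O)CC(=O)CCC1=C(OC)C(C)(C)c2onc(C)c2C1=O | intermediate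
19 | sodium enolate of 18 (not isolated) | COC(=O)[CH-]C(=O)CCC1=C(OC)C(C)(C)c2onc(C)c2C1=O.[Na+] | intermediate
20 | methyl 2-[(3-ethyl-6-methoxy-7,7-dimethyl-4-oxo-4,7-dihydro-1,2-benzoxazol-5-yl)methyl]-5-(6-methoxy-3,7,7-trimethyl-4-oxo-4,7-dihydro-1,2-benzoxazol-5-yl)-3-oxopentanoate, racemic | COC(=O)C(CC1=C(OC)C(C)(C)c2onc(CC)c2C1=O)C(=O)CCC1=C(OC)C(C)(C)c2onc(C)c2C1=O | intermediate
21 | methyl 2-(arm E)-4-(arm M)-3-(trimethylsilyloxy)but-2-enoate, E/Z mixture (not isolated) | COC(=O)C(CC1=C(OC)C(C)(C)c2onc(CC)c2C1=O)=C(O[Si](C)(C)C)CCC1=C(OC)C(C)(C)c2onc(C)c2C1=O | intermediate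
22 | (3Z)-1-methoxy-2-(arm E)-4-(arm M)-1,3-bis(trimethylsilyloxy)buta-1,3-diene, C1=C2 geometry mixed | COC(O[Si](C)(C)C)=C(CC1=C(OC)C(C)(C)c2onc(CC)c2C1=O)/C(O[Si](C)(C)C)=C/CC1=C(OC)C(C)(C)c2onc(C)c2C1=O | intermediate
23 | 1-[2-ethoxy-6-methoxy-3-(arm M)-5-(arm E)-4,6-bis(trimethylsilyloxy)cyclohexa-1,4-dien-1-yl]butan-1-one, diastereomer mixture (not isolated) | CCCC(=O)C1=C(OCC)C(CC2=C(OC)C(C)(C)c3onc(C)c3C2=O)C(O[Si](C)(C)C)=C(CC2=C(OC)C(C)(C)c3onc(CC)c3C2=O)C1(OC)O[Si](C)(C)C | intermediate
24 | 1-[2-ethoxy-4,6-dihydroxy-3-(arm M)-5-(arm E)phenyl]butan-1-one | CCCC(=O)c1c(OCC)c(CC2=C(OC)C(C)(C)c3onc(C)c3C2=O)c(O)c(CC2=C(OC)C(C)(C)c3onc(CC)c3C2=O)c1O | intermediate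
25 | 1-{3-[(6-hydroxy-3,7,7-trimethyl-4-oxo-4,7-dihydro-1,2-benzoxazol-5-yl)methyl]-5-[(3-ethyl-6-hydroxy-7,7-dimethyl-4-oxo-4,7-dihydro-1,2-benzoxazol-5-yl)methyl]-2,4,6-trihydroxyphenyl}butan-1-one | CCCC(=O)c1c(O)c(CC2=C(O)C(C)(C)c3onc(C)c3C2=O)c(O)c(CC2=C(O)C(C)(C)c3onc(CC)c3C2=O)c1O | intermediate
26 | 1-{3-{[5-(1-aminoethylidene)-2-hydroxy-3,3-dimethyl-4,6-dioxocyclohex-1-en-1-yl]methyl}-5-{[5-(1-aminopropylidene)-2-hydroxy-3,3-dimethyl-4,6-dioxocyclohex-1-en-1-yl]methyl}-2,4,6-trihydroxyphenyl}butan-1-one, tautomer mixture (not isolated) | CCCC(=O)c1c(O)c(CC2=C(O)C(C)(C)C(=O)C(=C(C)N)C2=O)c(O)c(CC2=C(O)C(C)(C)C(=O)C(=C(CC)N)C2=O)c1O | intermediate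
27 | CNP0325527.0, 1-{3-[(5-acetyl-2,6-dihydroxy-3,3-dimethyl-4-oxocyclohexa-1,5-dien-1-yl)methyl]-5-[(2,6-dihydroxy-3,3-dimethyl-4-oxo-5-propanoylcyclohexa-1,5-dien-1-yl)methyl]-2,4,6-trihydroxyphenyl}butan-1-one | CCCC(=O)c1c(O)c(CC2=C(O)C(C)(C)C(=O)C(C(C)=O)=C2O)c(O)c(CC2=C(O)C(C)(C)C(=O)C(C(=O)CC)=C2O)c1O | target

Total step count: 16
Longest linear sequence: 10 steps (steps 1, 2, 3, 4, 11, 12, 13, 14, 15, 16)

Steps most likely to fail

Step 14 (Proposed new method). The second bond may fail to form at the crowded ketene acetal carbon, leaving open-chain conjugate adducts. The diene may be protonated back to the keto ester. The ynone may be lost to hydration or ethene extrusion before it is attacked, or the diene may add to the ketone carbonyl instead of the alkyne. Fallback with known chemistry, setting out from bromides 5 and 10 and rejoining the route at 25: ring A is taken ready-made as commercial 1-(2,4,6-trihydroxyphenyl)butan-1-one (CCCC(=O)c1c(O)cc(O)cc1O). Its sodium salt (NaOMe, MeOH, 0 °C) is C-alkylated by 5 to give the mono-bridged phenone F1, and this is C-alkylated in the same way by 10 to give the doubly bridged phenone F2. BBr3 in CH2Cl2 then removes the two enol methyl groups and gives 25. Base-mediated C-alkylation of acylphloroglucinols with allylic halides is established; it loses material to O-alkylation and double alkylation, but the two free ring positions of the phenone are equivalent, so no regiochemical question arises.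

Step 16. The twofold hydrolysis of the strongly stabilised vinylogous amides may stall, and acid strong enough to drive it may let the methylene bridges migrate between rings once every oxygen is free. Fallback, setting out from 24 and rejoining at target 27: the order of unmasking is inverted and the hydrolysis is moved to base at a stage where the bridges are locked. Mo(CO)6 in MeCN/H2O opens both isoxazoles of 24 to the bis(enaminone) ether F3. Aqueous NaOH in MeOH at 60 °C, the usual hydrolysis of 2-(1-aminoalkylidene)-1,3-diones, gives the bis(acyl) ether F4; its outer rings still carry their methyl enol ethers and cannot form the enolate that bridge migration requires. BBr3 in CH2Cl2 then cleaves the three ethers and gives 27.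

Step 11. The hard, strongly basic dianion may attack the ring ketone or the methoxy-bearing enone carbon (SN2′) of the bromide, or decompose it by electron transfer, instead of displacing bromide. Fallback, setting out from 5 and rejoining at 18: the first bond is made with a soft malonate anion and the keto ester is built afterwards. Bromide 5 alkylates the sodium salt of di-tert-butyl malonate (NaH, THF, 0 °C) to give the malonate F5. CF3CO2H in CH2Cl2 followed by heating in toluene removes both tert-butyl groups and one carboxyl group and gives the propanoic acid F6. Activation with 1,1′-carbonyldiimidazole and decarboxylative Claisen condensation with Mg(O2CCH2CO2Me)2 in THF gives 18.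

Further compounds
F1 | step 14 | 1-{2,4,6-trihydroxy-3-[(6-methoxy-3,7,7-trimethyl-4-oxo-4,7-dihydro-1,2-benzoxazol-5-yl)methyl]phenyl}butan-1-one | CCCC(=O)c1c(O)cc(O)c(CC2=C(OC)C(C)(C)c3onc(C)c3C2=O)c1O
F2 | step 14 | 1-[2,4,6-trihydroxy-3-(arm M)-5-(arm E)phenyl]butan-1-one | CCCC(=O)c1c(O)c(CC2=C(OC)C(C)(C)c3onc(C)c3C2=O)c(O)c(CC2=C(OC)C(C)(C)c3onc(CC)c3C2=O)c1O
F3 | step 16 | 1-{3-{[5-(1-aminoethylidene)-2-methoxy-3,3-dimethyl-4,6-dioxocyclohex-1-en-1-yl]methyl}-5-{[5-(1-aminopropylidene)-2-methoxy-3,3-dimethyl-4,6-dioxocyclohex-1-en-1-yl]methyl}-2-ethoxy-4,6-dihydroxyphenyl}butan-1-one | CCCC(=O)c1c(OCC)c(CC2=C(OC)C(C)(C)C(=O)C(=C(C)N)C2=O)c(O)c(CC2=C(OC)C(C)(C)C(=O)C(=C(CC)N)C2=O)c1O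
F4 | step 16 | 1-{3-[(5-acetyl-6-hydroxy-2-methoxy-3,3-dimethyl-4-oxocyclohexa-1,5-dien-1-yl)methyl]-5-[(6-hydroxy-2-methoxy-3,3-dimethyl-4-oxo-5-propanoylcyclohexa-1,5-dien-1-yl)methyl]-2-ethoxy-4,6-dihydroxyphenyl}butan-1-one | CCCC(=O)c1c(OCC)c(CC2=C(OC)C(C)(C)C(=O)C(C(C)=O)=C2O)c(O)c(CC2=C(OC)C(C)(C)C(=O)C(C(=O)CC)=C2O)c1O
F5 | step 11 | di-tert-butyl 2-[(6-methoxy-3,7,7-trimethyl-4-oxo-4,7-dihydro-1,2-benzoxazol-5-yl)methyl]propanedioate | CC(C)(C)OC(=O)C(CC1=C(OC)C(C)(C)c2onc(C)c2C1=O)C(=O)OC(C)(C)C
F6 | step 11 | 3-(6-methoxy-3,7,7-trimethyl-4-oxo-4,7-dihydro-1,2-benzoxazol-5-yl)propanoic acid | OC(=O)CCC1=C(OC)C(C)(C)c2onc(C)c2C1=O
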